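**Plan**

1. Numbering (germacrane): C1 carbinol, C2–C3, C4–C5 epoxide (methyl C15 on C4), C6 lactone carbinol, C7, C8 tiglate carbinol, C9=C10 (methyl C14 on C10), C11, C12 lactone carbonyl, C13 CH2OH.
2. Retrosynthetic cuts, in order: the C5–O epoxide bond (back to a 4,5-diol with C5 inverted, held as an acetonide), then C6–C7 together with O6–C12, then the C8 ester, C7–C11 (aldol) and C1–C10.
3. Enabling feature: C6 sits in both rings, as the member of the ten-membered carbocycle bonded to C7 and as the oxygen-bearing carbon of the five-membered lactone whose C7=C11 bond holds C12 cis to C6. One addition of a C7 alkenyl metal to a C6 aldehyde therefore closes the carbocycle and leaves an alkoxide placed to close the butenolide.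
4. Forward: fragment A (C1–C6, C15; from geraniol) and fragment B (C7–C10, C14; from D-glyceraldehyde acetonide) are joined at C1–C10, C11–C13 are added at C7 by an aldol, the Z-enol triflate is made and C8 acylated, both rings close in one operation, and the epoxide is formed last.
5. Stereochemistry: C4 and C5 from Sharpless epoxidation (C4 inverted on hydrolysis, C5 inverted in the final epoxide closure), C8 from D-glyceraldehyde, C1 from CBS reduction, C6 from Felkin–Anh addition anti to the C5 oxygen, 9Z from a Z-iodoalkene, enoate Z geometry from a chelated enolate.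

Key step: step 22

Remark: locants in the names of intermediates are those of the target skeleton; epimer mixtures at centres that a later step removes (C1 in 12, C7 and C11 in 20, C11 in 21) are carried on unseparated.

**Route**

Step 1
Reactants: 1 geraniol
Product: 2 (2S,3S)-2,3-epoxygeraniol
Conditions: Ti(OiPr)4 (5 mol%), L-(+)-diethyl tartrate (6 mol%), t-BuOOH, 4 Å MS, CH2Cl2, −20 °C
Reagents that add atoms: tert-butyl hydroperoxide, CC(C)(C)OO
Why: Sharpless asymmetric epoxidation with the L-(+)-tartrate catalyst oxidises only the allylic 2,3-olefin and should set both epoxide carbons (2S,3S in geraniol numbering, the future C5 and C4), the distal olefin having no directing hydroxyl.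

Step 2
Reactants: 2 (2S,3S)-2,3-epoxygeraniol
Product: 3 (2S,3S)-2,3-epoxygeranyl 4-methoxybenzyl ether
Conditions: NaH, 4-methoxybenzyl chloride, Bu4NI (cat.), THF/DMF, 0 °C → rt
Reagents that add atoms: 4-methoxybenzyl chloride, COc1ccc(CCl)cc1
Why: Williamson etherification of the primary alkoxide should outrun Payne rearrangement at 0 °C and gives a C6 ether that lasts until its oxidative removal in step 20.

Step 3
Reactants: 3 (2S,3S)-2,3-epoxygeranyl 4-methoxybenzyl ether
Product: 4 (2S,3R)-1-(4-methoxybenzyloxy)-3,7-dimethyloct-6-ene-2,3-diol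
Conditions: HClO4 (cat.), THF/H2O (3:1), 0 °C → rt
Reagents that add atoms: water, O
Why: Acid-catalysed epoxide hydrolysis opens the protonated trisubstituted epoxide at its tertiary carbon with inversion (borderline SN2), so the future C4 is inverted to R while the future C5 is untouched.

Step 4
Reactants: 4 (2S,3R)-1-(4-methoxybenzyloxy)-3,7-dimethyloct-6-ene-2,3-diol
Product: 5 (4R,5S)-5-[(4-methoxybenzyloxy)methyl]-2,2,4-trimethyl-4-(4-methylpent-3-enyl)-1,3-dioxolane
Conditions: Me2C(OMe)2, PPTS (cat.), CH2Cl2, rt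
Reagents that add atoms: 2,2-dimethoxypropane, COC(C)(C)OC
Why: Acid-catalysed transketalisation closes the only possible 1,3-dioxolane, on the secondary and tertiary hydroxyls, without touching either stereocentre.

Step 5
Reactants: 5 (4R,5S)-5-[(4-methoxybenzyloxy)methyl]-2,2,4-trimethyl-4-(4-methylpent-3-enyl)-1,3-dioxolane
Product: 6 3-[(4R,5S)-5-[(4-methoxybenzyloxy)methyl]-2,2,4-trimethyl-1,3-dioxolan-4-yl]propanal (fragment A; CHO is C1)
Conditions: OsO4 (2 mol%), NaIO4, 2,6-lutidine, dioxane/H2O (3:1), rt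
Reagents that add atoms: osmium tetroxide, O=[Os](=O)(=O)=O; sodium periodate, [Na+].[O-]I(=O)(=O)=O
Why: Lemieux–Johnson oxidative cleavage (catalytic dihydroxylation, then periodate glycol cleavage, buffered by 2,6-lutidine) should cut the remaining trisubstituted olefin to the C1 aldehyde and leave the 4-methoxybenzyl ether and the ketal alone.

Step 6
Reactants: 7 (R)-2,2-dimethyl-1,3-dioxolane-4-carbaldehyde (D-glyceraldehyde acetonide)
Product: 8 (S)-4-[(Z)-2-iodoprop-1-enyl]-2,2-dimethyl-1,3-dioxolane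
Conditions: EtPPh3I, n-BuLi, THF, 0 °C → rt; I2, −78 °C; NaN(SiMe3)2, −78 → −20 °C; then 7, −78 °C → rt
Reagents that add atoms: ethyltriphenylphosphonium iodide, CC[P+](c1ccccc1)(c1ccccc1)c1ccccc1.[I-]; iodine, II
Why: Wittig olefination with the α-iodo ylide (Stork–Zhao type) should give the trisubstituted iodoalkene with iodine cis to the dioxolane carbon (Z) under kinetic control at low temperature, where the α-alkoxy aldehyde does not epimerise, so C8 comes unchanged from D-glyceraldehyde.

Step 7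
Reactants: 8 (S)-4-[(Z)-2-iodoprop-1-enyl]-2,2-dimethyl-1,3-dioxolane
Product: 9 (2S,3Z)-4-iodopent-3-ene-1,2-diol
Conditions: AcOH/H2O (4:1), rt
Reagents that add atoms: none
Why: Mild acid hydrolysis of the terminal isopropylidene ketal should free the 1,2-diol without ionising the allylic C–O bond or harming the iodoalkene.

Step 8
Reactants: 9 (2S,3Z)-4-iodopent-3-ene-1,2-diol
Product: 10 (2S,3Z)-4-iodo-1,2-bis(triethylsilyloxy)pent-3-ene (fragment B)
Conditions: Et3SiCl, imidazole, CH2Cl2, 0 °C → rt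
Reagents that add atoms: chlorotriethylsilane, CC[Si](Cl)(CC)CC
Why: Imidazole-promoted silylation of both hydroxyls gives a bis-silyl ether whose primary silyl group can later be oxidised off selectively.

Step 9
Reactants: 6 fragment A aldehyde; 10 fragment B iodide
Product: 12 coupled allylic alcohol (C1 epimers; 4R,5S,8S,9Z), via alkenylchromium dichloride 11 (not isolated)
Conditions: CrCl2 (4 equiv), NiCl2 (1 mol%), DMSO, rt
Reagents that add atoms: none
Why: Nozaki–Hiyama–Kishi coupling, in which nickel-catalysed formation of the alkenylchromium and its chemoselective 1,2-addition to the aldehyde form C1–C10 with retention of the Z geometry and without the silyl migration a lithium reagent would risk, the C1 configuration being left open because step 10 erases it.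

Step 10
Reactants: 12 coupled allylic alcohol (C1 epimers)
Product: 13 (4R,5S,8S,9Z)-9-en-1-one
Conditions: Dess–Martin periodinane, NaHCO3, CH2Cl2, 0 °C → rt
Reagents that add atoms: none
Why: Dess–Martin oxidation of the secondary allylic alcohol under bicarbonate buffer should give the Z-enone without isomerising the olefin or cleaving the silyl ethers.

Step 11
Reactants: 13 (4R,5S,8S,9Z)-9-en-1-one
Product: 14 (1R,4R,5S,8S,9Z)-allylic alcohol
Conditions: (S)-2-methyl-CBS-oxazaborolidine (20 mol%), BH3·SMe2, THF, −30 °C; MeOH quench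
Reagents that add atoms: none
Why: Corey–Bakshi–Shibata reduction, in which the (S)-oxazaborolidine binds the ketone with the α-methyl alkenyl group as the large substituent and delivers hydride in a 1,2-sense to the face that should give the 1R alcohol.

Step 12
Reactants: 14 (1R,4R,5S,8S,9Z)-allylic alcohol
Product: 15 C1 tert-butyldiphenylsilyl ether
Conditions: t-BuPh2SiCl, imidazole, DMAP (cat.), DMF, rt → 40 °C
Reagents that add atoms: tert-butylchlorodiphenylsilane, CC(C)(C)[Si](Cl)(c1ccccc1)c1ccccc1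
Why: Imidazole-promoted silylation protects the allylic C1 hydroxyl as the acid-stable silyl ether that the later ketal hydrolysis requires.

Step 13
Reactants: 15 C1 tert-butyldiphenylsilyl ether
Product: 16 C7 aldehyde (8S, OSiEt3 on C8)
Conditions: (COCl)2, DMSO, CH2Cl2, −78 → −40 °C; Et3N, −78 → 0 °C
Reagents that add atoms: none
Why: Under Swern conditions the chlorodimethylsulfonium ion desilylates and oxidises a primary triethylsilyl ether directly to the aldehyde while the secondary one stays, so C7 is unmasked in one step and the α-silyloxy aldehyde is used at once to avoid epimerisation at C8.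

Step 14
Reactants: 17 methyl 3-hydroxypropanoate
Product: 18 methyl 3-(tert-butyldiphenylsilyloxy)propanoate
Conditions: t-BuPh2SiCl, imidazole, CH2Cl2, rt
Reagents that add atoms: tert-butylchlorodiphenylsilane, CC(C)(C)[Si](Cl)(c1ccccc1)c1ccccc1
Why: Standard imidazole-promoted silylation of the primary alcohol gives the ester that carries C11, C12 and C13.

Step 15
Reactants: 18 methyl 3-(tert-butyldiphenylsilyloxy)propanoate; 16 C7 aldehyde
Product: 20 aldol adduct (β-hydroxy ester; mixture at C7 and C11), via lithium ester enolate 19 (not isolated)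
Conditions: LiN(iPr)2, THF, −78 °C; then 16, −78 °C; AcOH, −78 °C
Reagents that add atoms: none
Why: Aldol addition of the lithium ester enolate, made and used at −78 °C where loss of the β-silyloxy group is slow, should form C7–C11 faster than the aldehyde is enolised, and the new centres at C7 and C11 need no control because both become sp2.

Step 16
Reactants: 20 aldol adduct
Product: 21 β-keto ester (C7 ketone; C11 epimers)
Conditions: Dess–Martin periodinane, NaHCO3, CH2Cl2, 0 °C → rt
Reagents that add atoms: none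
Why: Dess–Martin oxidation converts the β-hydroxy ester into the β-keto ester under neutral buffered conditions that should not epimerise C8.

Step 17
Reactants: 21 β-keto ester
Product: 22 Z-enol triflate (C7 OTf cis to CO2Me; C8 OSiEt3)
Conditions: NaH, Et2O, 0 °C; Tf2O, −78 → −20 °C
Reagents that add atoms: trifluoromethanesulfonic anhydride, O=S(=O)(OS(=O)(=O)C(F)(F)F)C(F)(F)F
Why: O-Triflation of the sodium enolate, in which sodium is chelated between the enolate oxygen and the ester carbonyl, should fix the triflate cis to CO2Me (Z), the geometry the lactonisation needs, the far more acidic C11–H being removed in preference to C8–H.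

Step 18
Reactants: 22 Z-enol triflate
Product: 23 C8 alcohol
Conditions: HF·pyridine, pyridine, THF, 0 °C
Reagents that add atoms: none
Why: Buffered fluoride desilylation cleaves the secondary triethylsilyl ether far faster than the tert-butyldiphenylsilyl ethers and should leave the ketal, the 4-methoxybenzyl ether and the enol triflate intact.

Step 19
Reactants: 23 C8 alcohol; 24 tigloyl chloride
Product: 25 C8 tiglate
Conditions: pyridine, DMAP (cat.), CH2Cl2, 0 °C → rt
Reagents that add atoms: none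
Why: DMAP-catalysed acylation with the acid chloride in pyridine esterifies the hindered C8 alcohol with retention at C8 and, in the absence of a trialkylamine, without deconjugation of the tigloyl unit.

Step 20
Reactants: 25 C8 tiglate
Product: 26 C6 primary alcohol
Conditions: DDQ, CH2Cl2/pH 7 phosphate buffer (10:1), 0 °C → rt
Reagents that add atoms: none
Why: Oxidative cleavage of the 4-methoxybenzyl ether by DDQ (hydride abstraction, then hydrolysis of the oxocarbenium ion) frees the C6 hydroxyl under neutral conditions that should spare the silyl ethers, ketal, esters and triflate.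

Step 21
Reactants: 26 C6 primary alcohol
Product: 27 seco enol triflate aldehyde (1R,4R,5R,8S,9Z; C6 CHO)
Conditions: Dess–Martin periodinane, NaHCO3, CH2Cl2, 0 °C
Reagents that add atoms: none
Why: Dess–Martin oxidation gives the α,β-dialkoxy aldehyde without epimerising C5, and the aldehyde is taken on immediately.

Step 22
Reactants: 27 seco enol triflate aldehyde
Product: 30 ten-membered butenolide with 4,5-acetonide (1R,4R,5S,6S,8S,9Z), via alkenylchromium dichloride 28 (not isolated), via chromium alkoxide 29 (not isolated)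
Conditions: CrCl2 (10 equiv), NiCl2 (2 mol%), DMF, rt; 27 added by syringe pump to 2 mM
Reagents that add atoms: none
Why: Zerovalent nickel, formed from NiCl2 by CrCl2, inserts into the C7–O bond of the enol triflate and hands the alkenyl group to trivalent chromium, the alkenylchromium adds to the C6 aldehyde, and the resulting chromium alkoxide acylates itself on the neighbouring methyl ester with loss of methoxide. The closest known reaction type is the Nozaki–Hiyama–Kishi coupling of cis-β-halo or β-triflyloxy acrylates with aldehydes that ends in a butenolide, run here intramolecularly at high dilution. The ten-membered carbocycle closes by 1,2-addition of C7 to the C6 carbonyl (10-exo-trig, C6–C7 bond) and the five-membered lactone by acyl substitution of the C6 alkoxide at C12 (5-exo-trig), which the Z geometry of the enoate makes possible by holding C12 cis to the new C7–C6 bond. The one new stereocentre, C6, is controlled by C5: the alkenylchromium should attack the aldehyde face anti to the C5–O bond of the dioxolane (Felkin–Anh, non-chelation, as with glyceraldehyde acetonide) to give the 5,6-anti product. The step needs ring closure to outrun dimerisation and protonolysis, which high dilution and the chain-bending cis-dioxolane, 9Z olefin and Z-enoate favour, and it needs attack on the aldehyde in preference to the ester and tiglate carbonyls, which alkenylchromium reagents show.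

Step 23
Reactants: 30 ten-membered butenolide with 4,5-acetonide
Product: 31 4,5-diol (1R,4R,5S,6S,8S,9Z)
Conditions: CF3CO2H/H2O (4:1), CH2Cl2, 0 °C
Reagents that add atoms: none
Why: Acid-catalysed hydrolysis of the isopropylidene ketal frees the 4,5-diol while the tert-butyldiphenylsilyl ethers, the lactone and the tiglate should withstand cold aqueous acid.

Step 24
Reactants: 31 4,5-diol
Product: 32 4,5-epoxide bis-silyl ether (1R,4R,5R,6S,8S,9Z)
Conditions: PPh3, diisopropyl azodicarboxylate, toluene, 0 → 50 °C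
Reagents that add atoms: none
Why: Mitsunobu cyclodehydration, in which the phosphonium activates the secondary C5 hydroxyl (the tertiary one cannot be displaced) and the C4 alkoxide displaces it from the back side in a 3-exo-tet closure, should invert C5 and give the trans 4R,5R epoxide.

Step 25
Reactants: 32 4,5-epoxide bis-silyl ether
Product: 33 target CNP0167056.1
Conditions: HF·pyridine, pyridine, THF, 0 °C → rt
Reagents that add atoms: none
Why: Fluoride-mediated desilylation with pyridine-buffered HF·pyridine removes both tert-butyldiphenylsilyl ethers and should neither open the epoxide nor cleave the esters.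

**Compound list**

1 | geraniol | CC(C)=CCC/C(C)=C/CO | starting material
2 | (2S,3S)-2,3-epoxygeraniol | OC[C@@H]1O[C@@]1(C)CCC=C(C)C | intermediate
3 | (2S,3S)-2,3-epoxygeranyl 4-methoxybenzyl ether | COc1ccc(COC[C@@H]2O[C@@]2(C)CCC=C(C)C)cc1 | intermediate
4 | (2S,3R)-1-(4-methoxybenzyloxy)-3,7-dimethyloct-6-ene-2,3-diol | COc1ccc(COC[C@H](O)[C@](C)(O)CCC=C(C)C)cc1 | intermediate
5 | (4R,5S)-5-[(4-methoxybenzyloxy)methyl]-2,2,4-trimethyl-4-(4-methylpent-3-enyl)-1,3-dioxolane | COc1ccc(COC[C@@H]2OC(C)(C)O[C@]2(C)CCC=C(C)C)cc1 | intermediate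
6 | 3-[(4R,5S)-5-[(4-methoxybenzyloxy)methyl]-2,2,4-trimethyl-1,3-dioxolan-4-yl]propanal (fragment A) | COc1ccc(COC[C@@H]2OC(C)(C)O[C@]2(C)CCC=O)cc1 | intermediate
7 | (R)-2,2-dimethyl-1,3-dioxolane-4-carbaldehyde (D-glyceraldehyde acetonide) | O=C[C@H]1COC(C)(C)O1 | starting material
8 | (S)-4-[(Z)-2-iodoprop-1-enyl]-2,2-dimethyl-1,3-dioxolane | C/C(I)=C/[C@H]1COC(C)(C)O1 | intermediate
9 | (2S,3Z)-4-iodopent-3-ene-1,2-diol | C/C(I)=C/[C@H](O)CO | intermediate
10 | (2S,3Z)-4-iodo-1,2-bis(triethylsilyloxy)pent-3-ene (fragment B) | C/C(I)=C/[C@H](O[Si](CC)(CC)CC)CO[Si](CC)(CC)CC | intermediate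
11 | alkenylchromium dichloride from 10 (chromium on C10, Z retained) | C/C([Cr](Cl)Cl)=C/[C@H](O[Si](CC)(CC)CC)CO[Si](CC)(CC)CC | intermediate
12 | coupled allylic alcohol, C1 epimers (4R,5S,8S,9Z; C7 and C8 OSiEt3, 4,5-acetonide, C6 OPMB) | COc1ccc(COC[C@@H]2OC(C)(C)O[C@]2(C)CCC(O)/C(C)=C\[C@H](O[Si](CC)(CC)CC)CO[Si](CC)(CC)CC)cc1 | intermediate
13 | (4R,5S,8S,9Z)-9-en-1-one | COc1ccc(COC[C@@H]2OC(C)(C)O[C@]2(C)CCC(=O)/C(C)=C\[C@H](O[Si](CC)(CC)CC)CO[Si](CC)(CC)CC)cc1 | intermediate
14 | (1R,4R,5S,8S,9Z)-allylic alcohol | COc1ccc(COC[C@@H]2OC(C)(C)O[C@]2(C)CC[C@@H](O)/C(C)=C\[C@H](O[Si](CC)(CC)CC)CO[Si](CC)(CC)CC)cc1 | intermediate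
15 | C1 tert-butyldiphenylsilyl ether of 14 | COc1ccc(COC[C@@H]2OC(C)(C)O[C@]2(C)CC[C@@H](O[Si](c3ccccc3)(c3ccccc3)C(C)(C)C)/C(C)=C\[C@H](O[Si](CC)(CC)CC)CO[Si](CC)(CC)CC)cc1 | intermediate
16 | C7 aldehyde (1R,4R,5S,8S,9Z; C8 OSiEt3) | COc1ccc(COC[C@@H]2OC(C)(C)O[C@]2(C)CC[C@@H](O[Si](c3ccccc3)(c3ccccc3)C(C)(C)C)/C(C)=C\[C@H](O[Si](CC)(CC)CC)C=O)cc1 | intermediate
17 | methyl 3-hydroxypropanoate | COC(=O)CCO | starting material
18 | methyl 3-(tert-butyldiphenylsilyloxy)propanoate | COC(=O)CCO[Si](c1ccccc1)(c1ccccc1)C(C)(C)C | intermediate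
19 | lithium enolate of 18 | COC(O[Li])=CCO[Si](c1ccccc1)(c1ccccc1)C(C)(C)C | intermediate
20 | aldol adduct, β-hydroxy ester (mixture at C7 and C11) | COC(=O)C(CO[Si](c1ccccc1)(c1ccccc1)C(C)(C)C)C(O)[C@@H](O[Si](CC)(CC)CC)/C=C(/C)[C@H](O[Si](c1ccccc1)(c1ccccc1)C(C)(C)C)CC[C@@]1(C)OC(C)(C)O[C@H]1COCc1ccc(OC)cc1 | intermediate
21 | β-keto ester (C7 ketone; C11 epimers) | COC(=O)C(CO[Si](c1ccccc1)(c1ccccc1)C(C)(C)C)C(=O)[C@@H](O[Si](CC)(CC)CC)/C=C(/C)[C@H](O[Si](c1ccccc1)(c1ccccc1)C(C)(C)C)CC[C@@]1(C)OC(C)(C)O[C@H]1COCc1ccc(OC)cc1 | intermediate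
22 | Z-enol triflate (C8 OSiEt3) | COC(=O)/C(CO[Si](c1ccccc1)(c1ccccc1)C(C)(C)C)=C(\OS(=O)(=O)C(F)(F)F)[C@@H](O[Si](CC)(CC)CC)/C=C(/C)[C@H](O[Si](c1ccccc1)(c1ccccc1)C(C)(C)C)CC[C@@]1(C)OC(C)(C)O[C@H]1COCc1ccc(OC)cc1 | intermediate
23 | Z-enol triflate C8 alcohol | COC(=O)/C(CO[Si](c1ccccc1)(c1ccccc1)C(C)(C)C)=C(\OS(=O)(=O)C(F)(F)F)[C@@H](O)/C=C(/C)[C@H](O[Si](c1ccccc1)(c1ccccc1)C(C)(C)C)CC[C@@]1(C)OC(C)(C)O[C@H]1COCc1ccc(OC)cc1 | intermediate
24 | tigloyl chloride, (E)-2-methylbut-2-enoyl chloride | C/C=C(\C)C(Cl)=O | starting material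
25 | Z-enol triflate C8 tiglate (C6 OPMB) | COC(=O)/C(CO[Si](c1ccccc1)(c1ccccc1)C(C)(C)C)=C(\OS(=O)(=O)C(F)(F)F)[C@@H](OC(=O)/C(C)=C/C)/C=C(/C)[C@H](O[Si](c1ccccc1)(c1ccccc1)C(C)(C)C)CC[C@@]1(C)OC(C)(C)O[C@H]1COCc1ccc(OC)cc1 | intermediate
26 | Z-enol triflate C8 tiglate, C6 primary alcohol | COC(=O)/C(CO[Si](c1ccccc1)(c1ccccc1)C(C)(C)C)=C(\OS(=O)(=O)C(F)(F)F)[C@@H](OC(=O)/C(C)=C/C)/C=C(/C)[C@H](O[Si](c1ccccc1)(c1ccccc1)C(C)(C)C)CC[C@@]1(C)OC(C)(C)O[C@H]1CO | intermediate
27 | seco enol triflate aldehyde (1R,4R,5R,8S,9Z) | COC(=O)/C(CO[Si](c1ccccc1)(c1ccccc1)C(C)(C)C)=C(\OS(=O)(=O)C(F)(F)F)[C@@H](OC(=O)/C(C)=C/C)/C=C(/C)[C@H](O[Si](c1ccccc1)(c1ccccc1)C(C)(C)C)CC[C@@]1(C)OC(C)(C)O[C@H]1C=O | intermediate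
28 | C7 alkenylchromium dichloride of 27 | COC(=O)/C(CO[Si](c1ccccc1)(c1ccccc1)C(C)(C)C)=C(\[Cr](Cl)Cl)[C@@H](OC(=O)/C(C)=C/C)/C=C(/C)[C@H](O[Si](c1ccccc1)(c1ccccc1)C(C)(C)C)CC[C@@]1(C)OC(C)(C)O[C@H]1C=O | intermediate
29 | chromium alkoxide of the ten-membered hydroxy ester (6S) | COC(=O)/C(CO[Si](c1ccccc1)(c1ccccc1)C(C)(C)C)=C1/[C@@H](OC(=O)/C(C)=C/C)/C=C(/C)[C@H](O[Si](c2ccccc2)(c2ccccc2)C(C)(C)C)CC[C@@]2(C)OC(C)(C)O[C@H]2[C@H]1O[Cr](Cl)Cl | intermediate
30 | ten-membered butenolide with 4,5-acetonide, C1 and C13 silyl ethers (1R,4R,5S,6S,8S,9Z) | C/C=C(\C)C(=O)O[C@H]1/C=C(/C)[C@H](O[Si](c2ccccc2)(c2ccccc2)C(C)(C)C)CC[C@@]2(C)OC(C)(C)O[C@H]2[C@H]2OC(=O)C(CO[Si](c3ccccc3)(c3ccccc3)C(C)(C)C)=C12 | intermediate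
31 | 4,5-diol (1R,4R,5S,6S,8S,9Z) | C/C=C(\C)C(=O)O[C@H]1/C=C(/C)[C@H](O[Si](c2ccccc2)(c2ccccc2)C(C)(C)C)CC[C@@](C)(O)[C@@H](O)[C@H]2OC(=O)C(CO[Si](c3ccccc3)(c3ccccc3)C(C)(C)C)=C12 | intermediate
32 | 4,5-epoxide bis-silyl ether (1R,4R,5R,6S,8S,9Z) | C/C=C(\C)C(=O)O[C@H]1/C=C(/C)[C@H](O[Si](c2ccccc2)(c2ccccc2)C(C)(C)C)CC[C@@]2(C)O[C@@H]2[C@H]2OC(=O)C(CO[Si](c3ccccc3)(c3ccccc3)C(C)(C)C)=C12 | intermediate
33 | CNP0167056.1 (1R,4R,5R,6S,8S,9Z) | C/C=C(\C)C(=O)O[C@H]1/C=C(/C)[C@H](O)CC[C@@]2(C)O[C@@H]2[C@H]2OC(=O)C(CO)=C12 | target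

**Summary**

Total step count: 25. Longest linear sequence: 21 steps (geraniol to 33 through steps 1–5, 9–13 and 15–25).

Steps most likely to fail:

1. Step 22. Insertion of nickel into the crowded tetrasubstituted triflate and transfer to chromium may be slower than protonolysis of the alkenyl metal and intermolecular coupling, so that the strained ten-membered ring closes poorly. The fallback exchanges the leaving group by a separate route, so that the closure runs on a β-iodoenoate in DMSO with less nickel. It sets out from alcohol 23. Coupling with Me3SnSnMe3 under Pd(PPh3)4 and LiCl in THF at 60 °C should give alkenylstannane F1 with retention. I2 in CH2Cl2 at 0 °C gives Z-iodoenoate F2. Tigloyl chloride with pyridine and DMAP gives iodoenoate tiglate F3, DDQ frees the C6 hydroxyl in iodoenoate alcohol F4, and Dess–Martin oxidation gives iodo aldehyde F5. CrCl2 with catalytic NiCl2 in DMSO at high dilution then closes both rings through alkoxide 29, and the route is rejoined at 30.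

2. Step 24. The oxyphosphonium at the hindered C5 may lose the acidic C6 proton (elimination towards the butenolide) or stall at the cyclic phosphorane stage. The fallback separates activation from closure. It sets out from diol 31: MsCl and Et3N in CH2Cl2 at −20 °C should sulfonylate only the secondary hydroxyl to give C5 mesylate F6. K2CO3 in MeOH at 0 °C then closes the epoxide with inversion at C5, and the route is rejoined at 32.

3. Step 15. The lithium enolate may expel its β-silyloxy group (acrylate formation) or deprotonate the α-silyloxy aldehyde, eroding the yield and the C8 configuration. The fallback is a Lewis-acid Mukaiyama aldol under non-basic conditions. It sets out from ester 18, which is deprotonated with LiN(iPr)2 in THF at −78 °C in the presence of Me3SiCl to give silyl ketene acetal F7. F7 adds to aldehyde 16 with BF3·OEt2 in CH2Cl2 at −78 °C, and aqueous work-up rejoins the route at aldol 20.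

Further compounds
F1 | step 22 | C7 trimethylstannyl Z-enoate, C8 alcohol | COC(=O)/C(CO[Si](c1ccccc1)(c1ccccc1)C(C)(C)C)=C(\[Sn](C)(C)C)[C@@H](O)/C=C(/C)[C@H](O[Si](c1ccccc1)(c1ccccc1)C(C)(C)C)CC[C@@]1(C)OC(C)(C)O[C@H]1COCc1ccc(OC)cc1
F2 | step 22 | C7 iodo Z-enoate, C8 alcohol | COC(=O)/C(CO[Si](c1ccccc1)(c1ccccc1)C(C)(C)C)=C(\I)[C@@H](O)/C=C(/C)[C@H](O[Si](c1ccccc1)(c1ccccc1)C(C)(C)C)CC[C@@]1(C)OC(C)(C)O[C@H]1COCc1ccc(OC)cc1
F3 | step 22 | C7 iodo Z-enoate, C8 tiglate, C6 OPMB | COC(=O)/C(CO[Si](c1ccccc1)(c1ccccc1)C(C)(C)C)=C(\I)[C@@H](OC(=O)/C(C)=C/C)/C=C(/C)[C@H](O[Si](c1ccccc1)(c1ccccc1)C(C)(C)C)CC[C@@]1(C)OC(C)(C)O[C@H]1COCc1ccc(OC)cc1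
F4 | step 22 | C7 iodo Z-enoate, C8 tiglate, C6 alcohol | COC(=O)/C(CO[Si](c1ccccc1)(c1ccccc1)C(C)(C)C)=C(\I)[C@@H](OC(=O)/C(C)=C/C)/C=C(/C)[C@H](O[Si](c1ccccc1)(c1ccccc1)C(C)(C)C)CC[C@@]1(C)OC(C)(C)O[C@H]1CO
F5 | step 22 | seco iodoenoate aldehyde | COC(=O)/C(CO[Si](c1ccccc1)(c1ccccc1)C(C)(C)C)=C(\I)[C@@H](OC(=O)/C(C)=C/C)/C=C(/C)[C@H](O[Si](c1ccccc1)(c1ccccc1)C(C)(C)C)CC[C@@]1(C)OC(C)(C)O[C@H]1C=O
F6 | step 24 | C5 methanesulfonate of diol 31 | C/C=C(\C)C(=O)O[C@H]1/C=C(/C)[C@H](O[Si](c2ccccc2)(c2ccccc2)C(C)(C)C)CC[C@@](C)(O)[C@@H](OS(C)(=O)=O)[C@H]2OC(=O)C(CO[Si](c3ccccc3)(c3ccccc3)C(C)(C)C)=C12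
F7 | step 15 | trimethylsilyl ketene acetal of ester 18 | COC(O[Si](C)(C)C)=CCO[Si](c1ccccc1)(c1ccccc1)C(C)(C)C
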